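**Assumption (one line):** the peptide epoxidation catalyst, Shi-type ketone and tartrate enantiomers can each be chosen to give the descriptors shown. Unnumbered reagents (CBr4, H2O2, TBHP, I2, Oxone, MgBr2, CCl4) appear only in the "Reagents that add atoms" lines.

## Retrosynthetic overview
1. The CHBr–CCl(Me)2 terminus comes from the terminal prenyl olefin: asymmetric epoxidation, then tertiary bromohydrin, then bromonium/chloride opening with inversion at CHBr.
2. The tertiary vinyl carbinol comes from an (E)-allylic alcohol by Sharpless epoxidation and Zn reductive elimination of the epoxy iodide, which sets C3 (the carbinol carbon).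
3. Both rings of the 7-oxabicyclo[2.2.1]heptane form in one operation. A trans-epoxide-initiated 6-endo cation–olefin cyclization builds the cyclohexane (chair TS). The resulting tertiary cation is then trapped transannularly by the epoxide-derived oxygen, which closes the oxa-bridge.
4. The epoxy-polyene comes from farnesol: catalyst-controlled 6,7-epoxidation, C3 homologation with acetylacetone, then HWE. The enoate deactivates the tail olefin so ring B cannot form.

## Route

**Step 1**
Reactants: 1, (2E,6E)-farnesol
Product: 2, (2E)-3-methyl-5-[(2S,3S)-3-methyl-3-(4-methylpent-3-en-1-yl)oxiran-2-yl]pent-2-en-1-ol ((6S,7S)-6,7-epoxyfarnesol)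
Conditions: Asp-containing β-turn peptide (10 mol%), DIC, 30% aq. H2O2, DMAP (cat.), CH2Cl2, 0 °C
Reagents that add atoms: hydrogen peroxide, OO (supplies the epoxide O)
Why: An aspartyl peracid formed in situ is held by the peptide against the allylic OH and delivers O to the C6=C7 olefin (site- and enantioselective organocatalytic epoxidation), giving the trans-epoxide that defines C10/C11 of the final product.

**Step 2**
Reactants: 2
Product: 3, (2E)-1-bromo-3-methyl-5-[(2S,3S)-3-methyl-3-(4-methylpent-3-en-1-yl)oxiran-2-yl]pent-2-ene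
Conditions: PPh3, CBr4, CH2Cl2, 0 °C
Reagents that add atoms: carbon tetrabromide, BrC(Br)(Br)Br
Why: Appel bromination is an SN2 at the primary allylic carbon, with no transposition and the epoxide intact.

**Step 3**
Reactants: 3; 4, acetylacetone (pentane-2,4-dione)
Product: 5, (5E,9S,10S)-9,10-epoxy-6,10,14-trimethylpentadeca-5,13-dien-2-one
Conditions: (i) 4, K2CO3, acetone, 56 °C; (ii) K2CO3, MeOH/H2O, 60 °C
Reagents that add atoms: none (acetylacetone is the numbered reactant)
Why: C-Alkylation of the 1,3-diketone (SN2) followed by retro-Claisen deacetylation gives the methyl ketone that becomes C3; no stereocenter is touched.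

**Step 4**
Reactants: 5; 6, triethyl phosphonoacetate
Product: 7, ethyl (2E,6E,10S,11S)-10,11-epoxy-3,7,11,15-tetramethylhexadeca-2,6,14-trienoate
Conditions: NaH, THF, 0 → 25 °C; separate E/Z by SiO2 or AgNO3–SiO2
Reagents that add atoms: none (phosphonoacetate is the numbered reactant)
Why: Horner–Wadsworth–Emmons olefination gives the E-enoate (major, about 8:1). The electron-poor olefin is inert in the next cascade, and pure E geometry is needed for the later Sharpless epoxidation.

**Step 5**
Reactants: 7
Product: 8, ethyl (2E)-5-[(1R,2S,3S,4S)-1,3-dimethyl-3-(4-methylpent-3-en-1-yl)-7-oxabicyclo[2.2.1]heptan-2-yl]-3-methylpent-2-enoate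
Conditions: BF3·OEt2 (1.1 equiv), CH2Cl2, −78 → −40 °C, 2 h; aq. NaHCO3
Reagents that add atoms: none (isomerization)
Why: Proposed new method: BF3 opens the trans-epoxide at the tertiary C11 while the E-C6=C7 olefin attacks from the anti face through a chair-like 6-endo TS.
- Stereochemistry: the E-olefin and trans-epoxide place R1 (C6) and R2 (C11) equatorial, the C11 methyl axial and the C10–O equatorial, giving the cation at C7.
- The C10–O oxygen sits 1,4 across the ring and, after a chair→boat flip, captures the cation on the same face as its own bond. This gives the 7-oxanorbornane with R1 and the C11 methyl exo and R2 endo.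
- The enoate olefin is too electron-poor to start ring B, and the equatorial R2 prenyl olefin cannot reach C7.
- Closest known reactions: oxidosqualene-type epoxy-olefin cyclization, and 1,4-cineole-type transannular etherification of a 4-hydroxycyclohexyl cation.

**Step 6**
Reactants: 8
Product: 9, (2E)-5-[(1R,2S,3S,4S)-1,3-dimethyl-3-(4-methylpent-3-en-1-yl)-7-oxabicyclo[2.2.1]heptan-2-yl]-3-methylpent-2-en-1-ol
Conditions: DIBAL-H (2.5 equiv), CH2Cl2, −78 °C
Reagents that add atoms: none
Why: 1,2-reduction of the ester to the primary allylic alcohol; the ether, the prenyl olefin and the E geometry are untouched.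

**Step 7**
Reactants: 9
Product: 10, {(2S,3S)-3-[2-((1R,2S,3S,4S)-1,3-dimethyl-3-(4-methylpent-3-en-1-yl)-7-oxabicyclo[2.2.1]heptan-2-yl)ethyl]-3-methyloxiran-2-yl}methanol
Conditions: Ti(OiPr)4 (10 mol%), L-(+)-DET (12 mol%), TBHP, 4 Å MS, CH2Cl2, −20 °C
Reagents that add atoms: tert-butyl hydroperoxide, CC(C)(C)OO (supplies the epoxide O)
Why: Sharpless asymmetric epoxidation is hydroxyl-directed, so the allylic olefin reacts in preference to the isolated prenyl olefin. L-(+)-DET gives (2S,3S), which sets the C3 configuration.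

**Step 8**
Reactants: 10
Product: 11, (2R,3S)-2-(iodomethyl)-3-[2-((1R,2S,3S,4S)-1,3-dimethyl-3-(4-methylpent-3-en-1-yl)-7-oxabicyclo[2.2.1]heptan-2-yl)ethyl]-3-methyloxirane
Conditions: PPh3, I2, imidazole, CH2Cl2, 0 °C (use crude)
Reagents that add atoms: iodine, II
Why: Appel–Garegg iodination of the primary alcohol leaves the epoxide intact. The descriptor at C2 changes to R only because CH2I outranks the ring carbon; the spatial arrangement is unchanged.

**Step 9**
Reactants: 11
Product: 12, (3S)-5-[(1R,2S,3S,4S)-1,3-dimethyl-3-(4-methylpent-3-en-1-yl)-7-oxabicyclo[2.2.1]heptan-2-yl]-3-methylpent-1-en-3-ol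
Conditions: activated Zn dust, NaI (cat.), EtOH/THF (1:1), 25 → 40 °C
Reagents that add atoms: none
Why: Zn inserts at C–I, and β-alkoxide elimination cleaves the C2–O bond. This gives the vinyl group and leaves O on C3 as the tertiary alkoxide, so C3 is retained as (S) (Sharpless-type reductive fragmentation of an epoxy iodide).

**Step 10**
Reactants: 12
Product: 13, (3S)-5-[(1R,2S,3S,4S)-3-{2-[(2R)-3,3-dimethyloxiran-2-yl]ethyl}-1,3-dimethyl-7-oxabicyclo[2.2.1]heptan-2-yl]-3-methylpent-1-en-3-ol
Conditions: Shi fructose-derived ketone of the series giving the (R)-epoxide (30 mol%), Oxone, K2CO3, Bu4NHSO4, MeCN/DMM, aq. Na2B4O7–EDTA (pH about 10.5), 0 °C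
Reagents that add atoms: potassium peroxymonosulfate, OOS(=O)(=O)[O-].[K+] (supplies the epoxide O)
Why: Shi dioxirane epoxidation is organocatalytic and selective for the only remaining trisubstituted olefin; the vinyl group, tertiary allylic alcohol and ether are untouched. This sets the oxygen-bearing C14 as (R).

**Step 11**
Reactants: 13
Product: 14, (3S)-5-[(1R,2S,3S,4S)-3-[(3R)-4-bromo-3-hydroxy-4-methylpentyl]-1,3-dimethyl-7-oxabicyclo[2.2.1]heptan-2-yl]-3-methylpent-1-en-3-ol
Conditions: MgBr2·OEt2 (3 equiv), Et2O/CH2Cl2 (1:1), 0 °C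
Reagents that add atoms: magnesium bromide, [Mg+2].[Br-].[Br-]
Why: Lewis-acid epoxide opening by Br− occurs at the tertiary carbon (Markovnikov), with retention at C14–O.

**Step 12**
Reactants: 14
Product: 15, (3S)-5-[(1R,2S,3S,4S)-3-[(3S)-3-bromo-4-chloro-4-methylpentyl]-1,3-dimethyl-7-oxabicyclo[2.2.1]heptan-2-yl]-3-methylpent-1-en-3-ol
Conditions: PPh3, CCl4, 2,6-lutidine, CH3CN, 40 °C
Reagents that add atoms: carbon tetrachloride, ClC(Cl)(Cl)Cl
Why: Appel activation of the secondary alcohol (the tertiary alcohol does not react) is followed by anchimeric displacement by the neighbouring tertiary bromide. This inverts C14 and gives a bromonium ion, which chloride opens at the tertiary carbon (Markovnikov), leaving the (S)-CHBr–CCl(CH3)2 unit.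

## Compound list
1 | (2E,6E)-farnesol | `OC/C=C(\C)CC/C=C(\C)CCC=C(C)C` | starting material
2 | (6S,7S)-6,7-epoxyfarnesol | `OC/C=C(\C)CC[C@@H]1O[C@@]1(C)CCC=C(C)C` | intermediate
3 | (6S,7S)-6,7-epoxyfarnesyl bromide | `BrC/C=C(\C)CC[C@@H]1O[C@@]1(C)CCC=C(C)C` | intermediate
4 | acetylacetone | `CC(=O)CC(C)=O` | starting material
5 | (5E,9S,10S)-9,10-epoxy-6,10,14-trimethylpentadeca-5,13-dien-2-one | `CC(=O)CC/C=C(\C)CC[C@@H]1O[C@@]1(C)CCC=C(C)C` | intermediate
6 | triethyl phosphonoacetate | `CCOC(=O)CP(=O)(OCC)OCC` | starting material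
7 | epoxy-geranylgeranoate ethyl ester | `CCOC(=O)/C=C(\C)CC/C=C(\C)CC[C@@H]1O[C@@]1(C)CCC=C(C)C` | intermediate
8 | bicyclic enoate | `CCOC(=O)/C=C(\C)CC[C@H]1[C@](C)(CCC=C(C)C)[C@@H]2CC[C@@]1(C)O2` | intermediate
9 | bicyclic allylic alcohol | `OC/C=C(\C)CC[C@H]1[C@](C)(CCC=C(C)C)[C@@H]2CC[C@@]1(C)O2` | intermediate
10 | (2S,3S)-epoxy alcohol | `OC[C@@H]1O[C@@]1(C)CC[C@H]2[C@](C)(CCC=C(C)C)[C@@H]3CC[C@@]2(C)O3` | intermediate
11 | (2R,3S)-epoxy iodide | `IC[C@@H]1O[C@@]1(C)CC[C@H]2[C@](C)(CCC=C(C)C)[C@@H]3CC[C@@]2(C)O3` | intermediate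
12 | vinyl carbinol with prenyl terminus | `C=C[C@@](C)(O)CC[C@H]1[C@](C)(CCC=C(C)C)[C@@H]2CC[C@@]1(C)O2` | intermediate
13 | terminal (R)-epoxide | `C=C[C@@](C)(O)CC[C@H]1[C@](C)(CC[C@H]3OC3(C)C)[C@@H]2CC[C@@]1(C)O2` | intermediate
14 | tertiary bromohydrin | `C=C[C@@](C)(O)CC[C@H]1[C@](C)(CC[C@@H](O)C(C)(C)Br)[C@@H]2CC[C@@]1(C)O2` | intermediate
15 | (3S)-5-[(1R,2S,3S,4S)-3-[(3S)-3-bromo-4-chloro-4-methylpentyl]-1,3-dimethyl-7-oxabicyclo[2.2.1]heptan-2-yl]-3-methylpent-1-en-3-ol | `C=C[C@@](C)(O)CC[C@H]1[C@](C)(CC[C@H](Br)C(C)(C)Cl)[C@@H]2CC[C@@]1(C)O2` | target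

**Total steps:** 12. **Longest linear sequence:** 12 (from farnesol).

## Three steps most likely to fail
1. **Step 5 (proposed new cascade).** Meinwald rearrangement, proton loss to alkenes, or chloride/fluoride capture of the C7 cation could compete with O-capture.
   - Fallback (known chemistry, different approach): Cp2TiCl-mediated radical epoxide-opening 6-endo cyclization of 7 to the cyclohexanol bearing an alkene at C7. Then close the oxa-bridge by transannular hydroalkoxylation (PPTS, benzene, 80 °C, or PhSeCl followed by Bu3SnH).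
2. **Step 1 (site- and enantioselectivity of peptide epoxidation).** The 6,7 vs 10,11 vs 2,3 selectivity or the er may be insufficient.
   - Fallback: Sharpless epoxidation of geraniol (L-(+)-DET), then Appel bromide, acetylacetone alkylation/deacetylation, HWE and DIBAL. This converges on 2 in 5 steps.
3. **Step 12 (bromonium opening regio- and stereochemistry).** Chloride could attack C14, giving the swapped Cl/Br regioisomer, or the neopentyl-like oxyphosphonium could eliminate instead.
   - Fallback: Markovnikov bromochlorination of the prenyl olefin of 12 (NBS or a Br+ donor with Et4NCl). Separate the C14 epimers by preparative HPLC.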